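**Retrosynthetic overview**
1. Target 28 ⇐ TES removal ⇐ C8 ester made with inversion (Mitsunobu) from the 8-epi macrocyclic alcohol 22 and epoxy acid 26 (Sharpless epoxidation, then oxidation, of tiglyl alcohol).
2. Key bond C7–C8: the ten-membered ring is closed by a chromium-mediated reaction in which C7, the β-carbon of a 3-(bromomethyl)butenolide (a lactone homoenolate equivalent), adds to the C8 aldehyde; the same event unveils the α-methylene lactone.
3. Butenolide by ring-closing metathesis of a 2-(bromomethyl)acrylate; C1–C10 oxirane by Shi epoxidation; Z C4=C5 olefin by iron-catalysed carbomagnesiation of a propargylic alcohol.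
4. C3 and C6 carbinols by two zinc–ProPhenol alkynylations; E C1=C10 olefin by Negishi carboalumination and ethylene oxide opening.
5. Ring order: trisubstituted oxirane → butenolide → ten-membered carbocycle; the side-chain oxirane is made separately.

Assumption: compound 1 (the PMB ether of but-3-yn-1-ol) is taken as a catalogue chemical; germacrane atom numbers (C1–C15) are used for all intermediates.

**Route**

Step 1
Reactants: 1 1-[(but-3-yn-1-yloxy)methyl]-4-methoxybenzene; 2 oxirane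
Product: 5 (3E)-6-[(4-methoxybenzyl)oxy]-4-methylhex-3-en-1-ol, via alkenyldimethylalane 3 (not isolated), via lithium alkenylalanate 4 (not isolated)
Conditions: Me3Al, Cp2ZrCl2 (25 mol%), CH2Cl2, 0 °C to rt; n-BuLi, THF/hexane, −78 °C; then 2, −78 °C to rt
Reagents that add atoms: trimethylaluminium, C[Al](C)C
Why: Negishi zirconium-catalysed syn-carboalumination places the methyl and aluminium cis, fixing the E C1=C10 olefin, and the derived alanate opens ethylene oxide with retention of olefin geometry.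

Step 2
Reactants: 5 (3E)-6-[(4-methoxybenzyl)oxy]-4-methylhex-3-en-1-ol
Product: 6 (3E)-6-[(4-methoxybenzyl)oxy]-4-methylhex-3-enal
Conditions: Dess–Martin periodinane, CH2Cl2, 0 °C to rt
Reagents that add atoms: none
Why: Dess–Martin oxidation is neutral enough to give the β,γ-unsaturated aldehyde without migration of the trisubstituted olefin; the aldehyde is used at once.

Step 3
Reactants: 6 (3E)-6-[(4-methoxybenzyl)oxy]-4-methylhex-3-enal; 7 ethynyltrimethylsilane
Product: 8 (3S,5E)-8-[(4-methoxybenzyl)oxy]-6-methyl-1-(trimethylsilyl)oct-5-en-1-yn-3-ol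
Conditions: (R,R)-ProPhenol (20 mol%), Me2Zn, Ph3PO (40 mol%), toluene, 4 °C
Reagents that add atoms: none
Why: Trost dinuclear zinc–ProPhenol alkynylation, in which the ligand enantiomer is chosen for Re-face delivery of the alkynylzinc (from memory this is the (R,R)-ligand; its antipode is used if the sense proves opposite) to set C3 as S under catalyst control.

Step 4
Reactants: 8 (3S,5E)-8-[(4-methoxybenzyl)oxy]-6-methyl-1-(trimethylsilyl)oct-5-en-1-yn-3-ol
Product: 10 (3S,5E)-8-[(4-methoxybenzyl)oxy]-6-methyl-3-[(triethylsilyl)oxy]oct-5-en-1-yne, via bis-silyl compound 9 (not isolated)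
Conditions: TESCl, imidazole, CH2Cl2, 0 °C; then MeOH, K2CO3, 0 °C, 30 min
Reagents that add atoms: chlorotriethylsilane, CC[Si](Cl)(CC)CC
Why: One-pot O-silylation followed by base-catalysed methanolysis of the acetylenic C–Si bond, which is much faster than cleavage of the secondary TES ether.

Step 5
Reactants: 10 (3S,5E)-8-[(4-methoxybenzyl)oxy]-6-methyl-3-[(triethylsilyl)oxy]oct-5-en-1-yne; 11 (2E)-but-2-enal
Product: 12 (2E,4S,7S,9E)-12-[(4-methoxybenzyl)oxy]-10-methyl-7-[(triethylsilyl)oxy]dodeca-2,9-dien-5-yn-4-ol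
Conditions: (R,R)-ProPhenol (20 mol%), Me2Zn, Ph3PO (40 mol%), 11 (3 equiv), toluene, 4 °C
Reagents that add atoms: none
Why: A second zinc–ProPhenol alkynylation with the same ligand adds the alkyne to the Re face of the enal and sets C6 under catalyst control (labelled S here and R from compound 18 on, only because CIP priorities change).

Step 6
Reactants: 12 (2E,4S,7S,9E)-12-[(4-methoxybenzyl)oxy]-10-methyl-7-[(triethylsilyl)oxy]dodeca-2,9-dien-5-yn-4-ol
Product: 14 (2E,4S,5Z,7S,9E)-12-[(4-methoxybenzyl)oxy]-6,10-dimethyl-7-[(triethylsilyl)oxy]dodeca-2,5,9-trien-4-ol, via alkenylmagnesium bromide 13 (not isolated)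
Conditions: MeMgBr (5 equiv), Fe(acac)3 (20 mol%), THF, −78 to 0 °C; aq. NH4Cl
Reagents that add atoms: methylmagnesium bromide, C[Mg]Br
Why: Iron-catalysed alkoxide-directed syn-carbomagnesiation of a propargylic alcohol puts the methyl on the alkyne carbon distal to the free C6 alkoxide (C4) and magnesium on C5, so protonation gives the olefin with C3 and C6 cis (Z).

Step 7
Reactants: 14 (2E,4S,5Z,7S,9E)-12-[(4-methoxybenzyl)oxy]-6,10-dimethyl-7-[(triethylsilyl)oxy]dodeca-2,5,9-trien-4-ol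
Product: 15 (2E,4S,5Z,7S)-8-[(2R,3R)-3-{2-[(4-methoxybenzyl)oxy]ethyl}-3-methyloxiran-2-yl]-6-methyl-7-[(triethylsilyl)oxy]octa-2,5-dien-4-ol
Conditions: D-fructose-derived Shi ketone (30 mol%), KHSO5 (as the triple salt 2KHSO5·KHSO4·K2SO4), K2CO3, Bu4NHSO4, MeCN/CH2(OMe)2/aq. buffer pH 10.5, 0 °C
Reagents that add atoms: potassium peroxymonosulfate, [K+].[O-]S(=O)(=O)OO
Why: Shi asymmetric epoxidation by the chiral dioxirane attacks only the electron-rich trialkyl olefin (the other two are deactivated by allylic oxygen and are Z-trisubstituted or disubstituted), and the D-fructose ketone sets C1 and C10 as R,R under reagent control.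

Step 8
Reactants: 15 (2E,4S,5Z,7S)-8-[(2R,3R)-3-{2-[(4-methoxybenzyl)oxy]ethyl}-3-methyloxiran-2-yl]-6-methyl-7-[(triethylsilyl)oxy]octa-2,5-dien-4-ol; 16 2-(bromomethyl)prop-2-enoic acid
Product: 17 (2E,4S,5Z,7S)-8-[(2R,3R)-3-{2-[(4-methoxybenzyl)oxy]ethyl}-3-methyloxiran-2-yl]-6-methyl-7-[(triethylsilyl)oxy]octa-2,5-dien-4-yl 2-(bromomethyl)prop-2-enoate
Conditions: DIC, DMAP (5 mol%), CH2Cl2, −10 °C to rt
Reagents that add atoms: none
Why: Steglich esterification of the C6 alcohol, with DMAP kept low and cold to limit quaternisation by the allylic bromide; no stereocentre is touched.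

Step 9
Reactants: 17 (2E,4S,5Z,7S)-8-[(2R,3R)-3-{2-[(4-methoxybenzyl)oxy]ethyl}-3-methyloxiran-2-yl]-6-methyl-7-[(triethylsilyl)oxy]octa-2,5-dien-4-yl 2-(bromomethyl)prop-2-enoate
Product: 18 (5R)-3-(bromomethyl)-5-[(1Z,3S)-4-[(2R,3R)-3-{2-[(4-methoxybenzyl)oxy]ethyl}-3-methyloxiran-2-yl]-2-methyl-3-[(triethylsilyl)oxy]but-1-en-1-yl]furan-2(5H)-one
Conditions: second-generation Hoveyda–Grubbs catalyst (10 mol%), toluene (5 mM), 80 °C
Reagents that add atoms: none
Why: Ring-closing metathesis between the acrylate and the propenyl group closes the butenolide and expels propene, while the trisubstituted olefin and the oxirane are inert.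

Step 10
Reactants: 18 (5R)-3-(bromomethyl)-5-[(1Z,3S)-4-[(2R,3R)-3-{2-[(4-methoxybenzyl)oxy]ethyl}-3-methyloxiran-2-yl]-2-methyl-3-[(triethylsilyl)oxy]but-1-en-1-yl]furan-2(5H)-one
Product: 19 (5R)-3-(bromomethyl)-5-[(1Z,3S)-4-[(2R,3R)-3-(2-hydroxyethyl)-3-methyloxiran-2-yl]-2-methyl-3-[(triethylsilyl)oxy]but-1-en-1-yl]furan-2(5H)-one
Conditions: DDQ (1.3 equiv), CH2Cl2/pH 7 buffer (10:1), 0 °C
Reagents that add atoms: none
Why: Oxidative PMB cleavage is neutral and non-nucleophilic, so the allylic bromide, the oxirane, the butenolide and the TES ether survive.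

Step 11
Reactants: 19 (5R)-3-(bromomethyl)-5-[(1Z,3S)-4-[(2R,3R)-3-(2-hydroxyethyl)-3-methyloxiran-2-yl]-2-methyl-3-[(triethylsilyl)oxy]but-1-en-1-yl]furan-2(5H)-one
Product: 20 2-[(2R,3R)-3-{(2S,3Z)-4-[(2R)-4-(bromomethyl)-5-oxo-2,5-dihydrofuran-2-yl]-3-methyl-2-[(triethylsilyl)oxy]but-3-en-1-yl}-2-methyloxiran-2-yl]acetaldehyde
Conditions: Dess–Martin periodinane, NaHCO3, CH2Cl2, 0 °C; used at once
Reagents that add atoms: none
Why: Buffered Dess–Martin oxidation gives the base-sensitive β,γ-epoxy aldehyde without elimination.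

Step 12
Reactants: 20 2-[(2R,3R)-3-{(2S,3Z)-4-[(2R)-4-(bromomethyl)-5-oxo-2,5-dihydrofuran-2-yl]-3-methyl-2-[(triethylsilyl)oxy]but-3-en-1-yl}-2-methyloxiran-2-yl]acetaldehyde
Product: 22 (1R,3S,4Z,6R,7R,8S,10R)-1,10-epoxy-8-hydroxy-3-[(triethylsilyl)oxy]germacra-4,11(13)-dien-12,6-olide, via allylchromium dichloride 21 (not isolated)
Conditions: CrCl2 (10 equiv), THF, rt, slow addition of 20 (final 2 mM)
Reagents that add atoms: none
Why: Proposed new method: divalent chromium inserts into the allylic C–Br bond to give σ-allylchromium 21, whose ring-locked γ-carbon C7 (the β-carbon of the lactone) adds to the tethered C8 aldehyde through a six-membered chair on the butenolide face opposite the C5 substituent (C7 = R, trans-lactone) with the C9 chain equatorial (E-type allylmetal gives anti, C8 = S), the allyl shift releasing the exo-methylene; the closest known reactions are intermolecular chromium-mediated additions of 3-(bromomethyl)furan-2(5H)-one to aldehydes and Nozaki–Hiyama–Kishi allyl macrocyclisations to ten-membered germacranolides.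

Step 13
Reactants: 23 (2E)-2-methylbut-2-en-1-ol
Product: 24 [(2R,3R)-2,3-dimethyloxiran-2-yl]methanol
Conditions: Ti(OiPr)4 (10 mol%), D-(−)-diethyl tartrate (12 mol%), t-BuOOH, 4 Å sieves, CH2Cl2, −20 °C
Reagents that add atoms: tert-butyl hydroperoxide, CC(C)(C)OO
Why: Sharpless asymmetric epoxidation; by analogy with (E)-hex-2-en-1-ol (natural tartrate gives 2S,3S), the D-(−)-tartrate catalyst gives the 2R,3R epoxy alcohol with the two methyls cis.

Step 14
Reactants: 24 [(2R,3R)-2,3-dimethyloxiran-2-yl]methanol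
Product: 26 (2S,3R)-2,3-dimethyloxirane-2-carboxylic acid, via epoxy aldehyde 25 (not isolated)
Conditions: TEMPO (10 mol%), PhI(OAc)2 (2.2 equiv), MeCN/H2O (1:1), rt
Reagents that add atoms: water, O
Why: Oxoammonium oxidation through the aldehyde hydrate gives the glycidic acid without opening the oxirane; the configuration is unchanged and the C2 label becomes S only by priority.

Step 15
Reactants: 22 (1R,3S,4Z,6R,7R,8S,10R)-1,10-epoxy-8-hydroxy-3-[(triethylsilyl)oxy]germacra-4,11(13)-dien-12,6-olide; 26 (2S,3R)-2,3-dimethyloxirane-2-carboxylic acid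
Product: 27 (1R,3S,4Z,6R,7R,8R,10R)-1,10-epoxy-8-{[(2S,3R)-2,3-dimethyloxirane-2-carbonyl]oxy}-3-[(triethylsilyl)oxy]germacra-4,11(13)-dien-12,6-olide
Conditions: PPh3, DIAD, toluene, 0 °C to rt
Reagents that add atoms: none
Why: Mitsunobu esterification, in which the carboxylate displaces the C8 alkoxyphosphonium by SN2, inverting C8 from S to R and installing the ester in one operation.

Step 16
Reactants: 27 (1R,3S,4Z,6R,7R,8R,10R)-1,10-epoxy-8-{[(2S,3R)-2,3-dimethyloxirane-2-carbonyl]oxy}-3-[(triethylsilyl)oxy]germacra-4,11(13)-dien-12,6-olide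
Product: 28 (1R,3S,4Z,6R,7R,8R,10R)-1,10-epoxy-8-{[(2S,3R)-2,3-dimethyloxirane-2-carbonyl]oxy}-3-hydroxygermacra-4,11(13)-dien-12,6-olide (CNP0268255.5)
Conditions: HF·pyridine, excess pyridine, THF, 0 °C
Reagents that add atoms: none
Why: Buffered fluoride desilylation removes the labile allylic TES ether quickly at 0 °C, sparing both oxiranes, the ester and the α-methylene lactone.

**Compound list**
1 | 1-[(but-3-yn-1-yloxy)methyl]-4-methoxybenzene | C#CCCOCc1ccc(OC)cc1 | starting material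
2 | oxirane (ethylene oxide) | C1CO1 | starting material
3 | (E)-[4-(4-methoxybenzyloxy)-2-methylbut-1-en-1-yl]dimethylalane (not isolated) | C[Al](C)/C=C(\C)CCOCc1ccc(OC)cc1 | intermediate
4 | lithium butyl[(E)-4-(4-methoxybenzyloxy)-2-methylbut-1-en-1-yl]dimethylaluminate (not isolated) | [Li+].CCCC[Al-](C)(C)/C=C(\C)CCOCc1ccc(OC)cc1 | intermediate
5 | (3E)-6-[(4-methoxybenzyl)oxy]-4-methylhex-3-en-1-ol | OCC/C=C(\C)CCOCc1ccc(OC)cc1 | intermediate
6 | (3E)-6-[(4-methoxybenzyl)oxy]-4-methylhex-3-enal | O=CC/C=C(\C)CCOCc1ccc(OC)cc1 | intermediate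
7 | ethynyltrimethylsilane | C#C[Si](C)(C)C | starting material
8 | (3S,5E)-8-[(4-methoxybenzyl)oxy]-6-methyl-1-(trimethylsilyl)oct-5-en-1-yn-3-ol | C[Si](C)(C)C#C[C@@H](O)C/C=C(\C)CCOCc1ccc(OC)cc1 | intermediate
9 | (3S,5E)-8-[(4-methoxybenzyl)oxy]-6-methyl-3-[(triethylsilyl)oxy]-1-(trimethylsilyl)oct-5-en-1-yne (not isolated) | C[Si](C)(C)C#C[C@@H](O[Si](CC)(CC)CC)C/C=C(\C)CCOCc1ccc(OC)cc1 | intermediate
10 | (3S,5E)-8-[(4-methoxybenzyl)oxy]-6-methyl-3-[(triethylsilyl)oxy]oct-5-en-1-yne | C#C[C@@H](O[Si](CC)(CC)CC)C/C=C(\C)CCOCc1ccc(OC)cc1 | intermediate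
11 | (2E)-but-2-enal (crotonaldehyde) | C/C=C/C=O | starting material
12 | (2E,4S,7S,9E)-12-[(4-methoxybenzyl)oxy]-10-methyl-7-[(triethylsilyl)oxy]dodeca-2,9-dien-5-yn-4-ol | C/C=C/[C@H](O)C#C[C@@H](O[Si](CC)(CC)CC)C/C=C(\C)CCOCc1ccc(OC)cc1 | intermediate
13 | bromomagnesium alkoxide of 14 carrying MgBr on C5, cis to the new methyl (not isolated) | C/C=C/[C@H](O[Mg]Br)/C([Mg]Br)=C(/C)[C@@H](O[Si](CC)(CC)CC)C/C=C(\C)CCOCc1ccc(OC)cc1 | intermediate
14 | (2E,4S,5Z,7S,9E)-12-[(4-methoxybenzyl)oxy]-6,10-dimethyl-7-[(triethylsilyl)oxy]dodeca-2,5,9-trien-4-ol | C/C=C/[C@H](O)/C=C(/C)[C@@H](O[Si](CC)(CC)CC)C/C=C(\C)CCOCc1ccc(OC)cc1 | intermediate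
15 | (2E,4S,5Z,7S)-8-[(2R,3R)-3-{2-[(4-methoxybenzyl)oxy]ethyl}-3-methyloxiran-2-yl]-6-methyl-7-[(triethylsilyl)oxy]octa-2,5-dien-4-ol | C/C=C/[C@H](O)/C=C(/C)[C@@H](O[Si](CC)(CC)CC)C[C@H]1O[C@]1(C)CCOCc2ccc(OC)cc2 | intermediate
16 | 2-(bromomethyl)prop-2-enoic acid | C=C(CBr)C(=O)O | starting material
17 | (2E,4S,5Z,7S)-8-[(2R,3R)-3-{2-[(4-methoxybenzyl)oxy]ethyl}-3-methyloxiran-2-yl]-6-methyl-7-[(triethylsilyl)oxy]octa-2,5-dien-4-yl 2-(bromomethyl)prop-2-enoate | C/C=C/[C@H](OC(=O)C(=C)CBr)/C=C(/C)[C@@H](O[Si](CC)(CC)CC)C[C@H]1O[C@]1(C)CCOCc2ccc(OC)cc2 | intermediate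
18 | (5R)-3-(bromomethyl)-5-[(1Z,3S)-4-[(2R,3R)-3-{2-[(4-methoxybenzyl)oxy]ethyl}-3-methyloxiran-2-yl]-2-methyl-3-[(triethylsilyl)oxy]but-1-en-1-yl]furan-2(5H)-one | BrCC1=C[C@@H](/C=C(/C)[C@@H](O[Si](CC)(CC)CC)C[C@H]2O[C@]2(C)CCOCc3ccc(OC)cc3)OC1=O | intermediate
19 | (5R)-3-(bromomethyl)-5-[(1Z,3S)-4-[(2R,3R)-3-(2-hydroxyethyl)-3-methyloxiran-2-yl]-2-methyl-3-[(triethylsilyl)oxy]but-1-en-1-yl]furan-2(5H)-one | BrCC1=C[C@@H](/C=C(/C)[C@@H](O[Si](CC)(CC)CC)C[C@H]2O[C@]2(C)CCO)OC1=O | intermediate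
20 | 2-[(2R,3R)-3-{(2S,3Z)-4-[(2R)-4-(bromomethyl)-5-oxo-2,5-dihydrofuran-2-yl]-3-methyl-2-[(triethylsilyl)oxy]but-3-en-1-yl}-2-methyloxiran-2-yl]acetaldehyde | BrCC1=C[C@@H](/C=C(/C)[C@@H](O[Si](CC)(CC)CC)C[C@H]2O[C@]2(C)CC=O)OC1=O | intermediate
21 | allylchromium dichloride of 20, CH2CrCl2 in place of CH2Br (not isolated) | Cl[Cr](Cl)CC1=C[C@@H](/C=C(/C)[C@@H](O[Si](CC)(CC)CC)C[C@H]2O[C@]2(C)CC=O)OC1=O | intermediate
22 | (1R,3S,4Z,6R,7R,8S,10R)-1,10-epoxy-8-hydroxy-3-[(triethylsilyl)oxy]germacra-4,11(13)-dien-12,6-olide (8α-OH, trans-fused lactone) | C=C1C(=O)O[C@@H]2/C=C(/C)[C@@H](O[Si](CC)(CC)CC)C[C@H]3O[C@]3(C)C[C@H](O)[C@@H]12 | intermediate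
23 | (2E)-2-methylbut-2-en-1-ol (tiglyl alcohol) | C/C=C(\C)CO | starting material
24 | [(2R,3R)-2,3-dimethyloxiran-2-yl]methanol | OC[C@@]1(C)O[C@@H]1C | intermediate
25 | (2S,3R)-2,3-dimethyloxirane-2-carbaldehyde (not isolated) | O=C[C@@]1(C)O[C@@H]1C | intermediate
26 | (2S,3R)-2,3-dimethyloxirane-2-carboxylic acid | OC(=O)[C@@]1(C)O[C@@H]1C | intermediate
27 | (1R,3S,4Z,6R,7R,8R,10R)-1,10-epoxy-8-{[(2S,3R)-2,3-dimethyloxirane-2-carbonyl]oxy}-3-[(triethylsilyl)oxy]germacra-4,11(13)-dien-12,6-olide | C=C1C(=O)O[C@@H]2/C=C(/C)[C@@H](O[Si](CC)(CC)CC)C[C@H]3O[C@]3(C)C[C@@H](OC(=O)[C@@]4(C)O[C@@H]4C)[C@@H]12 | intermediate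
28 | (1R,3S,4Z,6R,7R,8R,10R)-1,10-epoxy-8-{[(2S,3R)-2,3-dimethyloxirane-2-carbonyl]oxy}-3-hydroxygermacra-4,11(13)-dien-12,6-olide (CNP0268255.5) | C=C1C(=O)O[C@@H]2/C=C(/C)[C@@H](O)C[C@H]3O[C@]3(C)C[C@@H](OC(=O)[C@@]3(C)O[C@@H]3C)[C@@H]12 | target

**Step count and risks**

Total step count: 16 (14 on the main line, 2 for acid 26).
Longest linear sequence: 14 steps (steps 1–12, 15, 16).

The three steps most likely to fail:

Step 12 (ring closure). The risks are oligomerisation, attack on the wrong butenolide face (cis-lactone), and translactonisation of the chromium alkoxide onto C12. Fallback: setting out from 19, the allylic bromide is exchanged for boron (B2pin2, Pd2(dba)3 cat., toluene, 50 °C) to give the isolable pinacol allylboronate alcohol F1. Buffered Dess–Martin oxidation then gives the boronate aldehyde F2. Heating F2 in toluene at 80 °C and 1 mM closes the ring by intramolecular allylboration through the same chair arrangement, with no metal reductant and no Lewis-acidic salts, and aqueous work-up of the borate returns the route at 22.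

Step 15 (Mitsunobu with an α-quaternary acid on a ring alcohol). The risks are slow displacement and elimination toward C7. Fallback: setting out from 22, inversion is done first with a small, strong acid (chloroacetic acid, PPh3, DIAD) to give the 8β-chloroacetate F3. Thiourea and NaHCO3 in ethanol then release the 8β-alcohol F4 under neutral conditions. F4 is acylated with retention by the mixed anhydride of 26 (2,4,6-trichlorobenzoyl chloride, Et3N, then DMAP, toluene), which rejoins the route at 27.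

Step 6 (carbomagnesiation next to a bulky propargylic silyl ether). The risks are poor regiocontrol or no reaction. Fallback: setting out from 10, lithiation (n-BuLi, −78 °C) and methyl chloroformate give the ynoate F5. Me2CuLi at −78 °C adds syn and low-temperature protonation gives the Z-enoate F6. i-Bu2AlH gives the Z-allylic alcohol F7 and MnO2 gives the Z-enal F8. Catalyst-controlled Si-face addition of (E)-prop-1-enylzinc (from propyne, Cy2BH, then Me2Zn, with an amino-alcohol ligand) then rejoins the route at 14.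

Further compounds
F1 | step 12 | (5R)-5-[(1Z,3S)-4-[(2R,3R)-3-(2-hydroxyethyl)-3-methyloxiran-2-yl]-2-methyl-3-[(triethylsilyl)oxy]but-1-en-1-yl]-3-[(4,4,5,5-tetramethyl-1,3,2-dioxaborolan-2-yl)methyl]furan-2(5H)-one | CC1(C)OB(CC2=C[C@@H](/C=C(/C)[C@@H](O[Si](CC)(CC)CC)C[C@H]3O[C@]3(C)CCO)OC2=O)OC1(C)C
F2 | step 12 | 2-[(2R,3R)-2-methyl-3-{(2S,3Z)-3-methyl-4-[(2R)-5-oxo-4-[(4,4,5,5-tetramethyl-1,3,2-dioxaborolan-2-yl)methyl]-2,5-dihydrofuran-2-yl]-2-[(triethylsilyl)oxy]but-3-en-1-yl}oxiran-2-yl]acetaldehyde | CC1(C)OB(CC2=C[C@@H](/C=C(/C)[C@@H](O[Si](CC)(CC)CC)C[C@H]3O[C@]3(C)CC=O)OC2=O)OC1(C)C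
F3 | step 15 | (1R,3S,4Z,6R,7R,8R,10R)-8-(chloroacetoxy)-1,10-epoxy-3-[(triethylsilyl)oxy]germacra-4,11(13)-dien-12,6-olide | C=C1C(=O)O[C@@H]2/C=C(/C)[C@@H](O[Si](CC)(CC)CC)C[C@H]3O[C@]3(C)C[C@@H](OC(=O)CCl)[C@@H]12
F4 | step 15 | (1R,3S,4Z,6R,7R,8R,10R)-1,10-epoxy-8-hydroxy-3-[(triethylsilyl)oxy]germacra-4,11(13)-dien-12,6-olide | C=C1C(=O)O[C@@H]2/C=C(/C)[C@@H](O[Si](CC)(CC)CC)C[C@H]3O[C@]3(C)C[C@@H](O)[C@@H]12
F5 | step 6 | methyl (4S,6E)-9-[(4-methoxybenzyl)oxy]-7-methyl-4-[(triethylsilyl)oxy]non-6-en-2-ynoate | COC(=O)C#C[C@@H](O[Si](CC)(CC)CC)C/C=C(\C)CCOCc1ccc(OC)cc1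
F6 | step 6 | methyl (2Z,4S,6E)-9-[(4-methoxybenzyl)oxy]-3,7-dimethyl-4-[(triethylsilyl)oxy]nona-2,6-dienoate | COC(=O)/C=C(/C)[C@@H](O[Si](CC)(CC)CC)C/C=C(\C)CCOCc1ccc(OC)cc1
F7 | step 6 | (2Z,4S,6E)-9-[(4-methoxybenzyl)oxy]-3,7-dimethyl-4-[(triethylsilyl)oxy]nona-2,6-dien-1-ol | OC/C=C(/C)[C@@H](O[Si](CC)(CC)CC)C/C=C(\C)CCOCc1ccc(OC)cc1
F8 | step 6 | (2Z,4S,6E)-9-[(4-methoxybenzyl)oxy]-3,7-dimethyl-4-[(triethylsilyl)oxy]nona-2,6-dienal | O=C/C=C(/C)[C@@H](O[Si](CC)(CC)CC)C/C=C(\C)CCOCc1ccc(OC)cc1
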